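## Retrosynthetic overview

1. Locants used throughout: ten-membered ring C1–C10 with C1=C10(CH3), C2H2–C3H2, C4(CH3)=C5, C6 (OH), C7 (isopropyl), C8 (O-feruloyl), C9H2; the cyclohexane precursors are ring C5–C10 of the same atoms.
2. Late stage: phenol acetate and C6 PMB ether come off last; C8–O is acylated with 4-O-acetylferulic acid; C5–H comes from a C5 enol triflate.
3. Key disconnection, bond C2–C3: ring atoms C10=C1–C2–C3–C4=C5 form a 1,5-diene, so the ten-membered ring is the [3,3] ring-expansion product of a six-membered ring (C5–C10) with a vinyl group on C10 and an isopropenyl group plus a temporary oxy-anion on C5 (anionic oxy-Cope; the C5 oxygen leaves later as triflate).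
4. The cyclohexane template sets C6, C7 and C8: (S)-4-silyloxycyclohexenone, α′-methylation and α′-vinylation (C10), anti conjugate addition of isopropyl (C7), trans-diaxial epoxide opening (C6–O), isopropenyl addition to the C5 ketone.
5. Ring order: six-membered ring from the starting enone; ten-membered ring in step 10 by six-to-ten ring expansion.

Key step: step 10

Assumption: enone 1 is taken as a purchasable single enantiomer; its silyloxy carbon becomes C8, and with the isopropyl group drawn up the target has C6–OH up (cis) and C8–O down (trans).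

## Route

Step 1
Reactants: 1 (S)-4-[(tert-butyldimethylsilyl)oxy]cyclohex-2-en-1-one
Product: 2 (4S)-4-[(tert-butyldimethylsilyl)oxy]-6-methylcyclohex-2-en-1-one (both epimers at the methyl carbon C10)
Conditions: LiN(iPr)2 (1.1 equiv), THF, −78 °C; MeI, DMPU, −78 to −30 °C
Reagents that add atoms: iodomethane, CI
Why: Kinetic deprotonation of the enone by the lithium amide occurs at the only saturated α-carbon (C10) and the cross-conjugated enolate is C-methylated (α′-alkylation of a cyclohexenone); the new centre is planarised again in step 2, so its configuration does not matter.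

Step 2
Reactants: 2 (4S)-4-[(tert-butyldimethylsilyl)oxy]-6-methylcyclohex-2-en-1-one
Product: 3 6-methyl-6-[2-(phenylsulfinyl)ethyl] enone
Conditions: LiN(iPr)2 (1.1 equiv), THF, −78 °C; phenyl vinyl sulfoxide, −78 to 0 °C; H2O quench
Reagents that add atoms: phenyl vinyl sulfoxide, C=CS(=O)c1ccccc1
Why: The same carbon is deprotonated again and the tetrasubstituted lithium enolate adds to phenyl vinyl sulfoxide as a vinyl cation equivalent (Michael addition), the electrophile being expected to enter anti to the C8 silyloxy group, which sets the quaternary centre C10 with the two-carbon arm trans to OTBS.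

Step 3
Reactants: 3 6-methyl-6-[2-(phenylsulfinyl)ethyl] enone
Product: 4 (4S,6R)-4-[(tert-butyldimethylsilyl)oxy]-6-ethenyl-6-methylcyclohex-2-en-1-one
Conditions: toluene, NaHCO3 (solid), 110 °C
Reagents that add atoms: none
Why: Thermal syn-elimination of the alkyl aryl sulfoxide (sulfoxide pyrolysis) can only take a hydrogen of the neighbouring CH2 and unveils the vinyl group on the quaternary carbon without touching any stereocentre.

Step 4
Reactants: 4 (4S,6R)-4-[(tert-butyldimethylsilyl)oxy]-6-ethenyl-6-methylcyclohex-2-en-1-one
Product: 6 cyclohexenyl triflate (C5–OTf; C5=C6; C7 isopropyl), via chloromagnesium enolate 5 (not isolated)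
Conditions: i-PrMgCl (1.3 equiv), CuBr·SMe2 (10 mol %), THF, −78 °C; then PhNTf2, DMPU, −78 °C to rt
Reagents that add atoms: isopropylmagnesium chloride, CC(C)[Mg]Cl; N-phenylbis(trifluoromethanesulfonimide), O=S(=O)(N(c1ccccc1)S(=O)(=O)C(F)(F)F)C(F)(F)F
Why: Copper-catalysed conjugate addition of the Grignard reagent occurs anti to the adjacent C8 silyloxy group, as is general for 4-silyloxycyclohexenones, which sets C7 trans to C8, and the regio-defined enolate is O-sulfonylated in the same flask (conjugate addition–enolate triflation).

Step 5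
Reactants: 6 cyclohexenyl triflate
Product: 7 cyclohexene (C5=C6; C7 isopropyl; C8 OTBS; C10 methyl and vinyl)
Conditions: Pd(OAc)2 (5 mol %), PPh3 (10 mol %), HCO2H, Bu3N, DMF, 60 °C
Reagents that add atoms: none
Why: Palladium-catalysed formate reduction of the enol triflate (oxidative addition to zerovalent palladium, formate exchange, loss of CO2, reductive elimination) replaces OTf by H and leaves the C5=C6 alkene with the vinyl group untouched.

Step 6
Reactants: 7 cyclohexene
Product: 8 C5–C6 epoxide
Conditions: mCPBA (1.1 equiv), NaHCO3, CH2Cl2, 0 °C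
Reagents that add atoms: 3-chloroperoxybenzoic acid, OOC(=O)c1cccc(Cl)c1
Why: In this Prilezhaev epoxidation the peracid selects the cis-disubstituted ring alkene over the monosubstituted vinyl group and attacks the face opposite the pseudo-axial C10 vinyl group and the allylic C7 isopropyl group, so the oxirane oxygen lies trans to both.

Step 7
Reactants: 8 C5–C6 epoxide
Product: 9 C5 alcohol with C6 PMB ether
Conditions: 4-methoxybenzyl alcohol (5 equiv), Yb(OTf)3 (10 mol %), CH2Cl2, 0 °C to rt
Reagents that add atoms: 4-methoxybenzyl alcohol, COc1ccc(CO)cc1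
Why: Lewis-acid-catalysed alcoholysis of the epoxide is expected at C6, away from the neopentyl C5, in the trans-diaxial (Fürst–Plattner) sense, so the ether oxygen enters with inversion cis to the C7 isopropyl group and C5 keeps the epoxide oxygen as a free hydroxyl.

Step 8
Reactants: 9 C5 alcohol with C6 PMB ether
Product: 10 C5 ketone with axial C6 PMB ether
Conditions: Dess–Martin periodinane, NaHCO3, CH2Cl2, rt
Reagents that add atoms: none
Why: Dess–Martin oxidation of the hindered secondary alcohol runs under buffered conditions that should not epimerise the α-alkoxy centre C6 and leaves the PMB ether, the silyl ether and the vinyl group intact.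

Step 9
Reactants: 10 C5 ketone with axial C6 PMB ether
Product: 11 trans-dialkenyl carbinol (C5 OH and isopropenyl)
Conditions: CH2=C(CH3)MgBr (2 equiv), LaCl3·2LiCl (1 equiv), THF, 0 °C
Reagents that add atoms: isopropenylmagnesium bromide, C=C(C)[Mg]Br
Why: In the chair with equatorial isopropyl and silyloxy groups the C6 ether and the C10 vinyl group are both axial on one face, so this lanthanum-promoted 1,2-addition of the alkenyl Grignard reagent must come from the opposite face (axial attack, consistent with the polar Felkin–Anh model), which sets C5 with the isopropenyl group trans to the C10 vinyl group.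

Step 10
Reactants: 11 trans-dialkenyl carbinol
Product: 14 ten-membered enol triflate, via potassium alkoxide 12 (not isolated), via potassium enolate 13 (not isolated)
Conditions: KH (1.5 equiv), 18-crown-6 (1.5 equiv), THF, 0 to 25 °C (to 45 °C if needed); then PhNTf2, −78 to 0 °C
Reagents that add atoms: N-phenylbis(trifluoromethanesulfonimide), O=S(=O)(N(c1ccccc1)S(=O)(=O)C(F)(F)F)C(F)(F)F
Why: Deprotonation gives potassium alkoxide 12, whose oxy-anion weakens the C5–C10 bond, and a [3,3]-sigmatropic shift through a chair transition state joins the CH2 terminus of the C10 vinyl group to the CH2 terminus of the C5 isopropenyl group while C5–C10 breaks, giving the ten-membered potassium enolate 13, which is then O-sulfonylated. The closest known reaction type is the anionic oxy-Cope ring expansion of trans-1,2-dialkenylcyclohexanols to (E)-cyclodec-5-enones with trapping of the enolate. The ten-membered ring is closed by four-atom ring expansion of the six-membered ring, the new bond being made inside a six-membered pericyclic array and not by end-to-end cyclisation. No stereocentre is created; the two stereogenic alkenes are set by the chair transition state reached from the ring-inverted cyclohexane conformer with both alkenyl groups equatorial, in which the ring bonds to C9 and C6 lie pseudo-equatorial, giving the E C1=C10 alkene and the enolate with C3 and C6 trans. The step needs the trans relationship of the two alkenyl groups (set in step 9), chair-over-boat selectivity and irreversibility, the last secured by enolate formation; the ring inversion places the isopropyl and silyloxy groups axial, a cost of a few kcal/mol that the alkoxide acceleration should absorb. Sulfonylation on oxygen fixes the enolate regiochemistry and geometry for step 11, and C6, C7 and C8 are spectators.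

Step 11
Reactants: 14 ten-membered enol triflate
Product: 15 (1(10)E,4E)-diene with C6 PMB ether and C8 silyl ether
Conditions: Pd(OAc)2 (5 mol %), PPh3 (10 mol %), HCO2H, Bu3N, DMF, 40 °C
Reagents that add atoms: none
Why: In this second palladium-catalysed formate reduction the alkenylpalladium intermediate keeps its geometry, so H replaces OTf with retention and the (E)-trisubstituted C4=C5 alkene results; the low temperature avoids Cope rearrangement of the 1,5-diene.

Step 12
Reactants: 15 (1(10)E,4E)-diene with C6 PMB ether and C8 silyl ether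
Product: 16 C8 alcohol
Conditions: Bu4NF, THF, 0 °C to rt
Reagents that add atoms: none
Why: Fluoride-mediated cleavage of the secondary silyl ether frees the C8 hydroxyl while the PMB ether and both alkenes are inert.

Step 13
Reactants: 16 C8 alcohol; 17 (E)-3-(4-acetoxy-3-methoxyphenyl)prop-2-enoic acid
Product: 18 C8 4-O-acetylferulate with C6 PMB ether
Conditions: DCC, DMAP (cat.), CH2Cl2, 0 °C to rt
Reagents that add atoms: none
Why: Steglich esterification (carbodiimide activation, acyl transfer through the acylpyridinium of DMAP) acylates the only free hydroxyl with retention at C8, and the phenol is masked as its acetate to prevent self-condensation.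

Step 14
Reactants: 18 C8 4-O-acetylferulate with C6 PMB ether
Product: 19 C6 alcohol (phenol still acetylated)
Conditions: DDQ, CH2Cl2–pH 7 phosphate buffer, 0 °C
Reagents that add atoms: none
Why: Oxidative cleavage of the PMB ether by DDQ (benzylic hydride abstraction, hydrolysis of the oxocarbenium ion) in buffered two-phase medium frees the allylic C6 hydroxyl without the acid that would trigger transannular cyclisation of the 1,5-diene.

Step 15
Reactants: 19 C6 alcohol (phenol still acetylated)
Product: 20 target compound
Conditions: pyrrolidine (3 equiv), CH2Cl2, 0 °C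
Reagents that add atoms: none
Why: Aminolysis of the aryl acetate by the secondary amine is much faster than attack on the alkyl cinnamate, so the phenol should be unmasked at 0 °C without ester cleavage or acyl migration to the C6 hydroxyl.

## Compound list

1 | (S)-4-[(tert-butyldimethylsilyl)oxy]cyclohex-2-en-1-one (C=O is C5, CH–OTBS is C8) | O=C1C=C[C@@H](O[Si](C)(C)C(C)(C)C)CC1 | starting material
2 | (4S)-4-[(tert-butyldimethylsilyl)oxy]-6-methylcyclohex-2-en-1-one, both epimers at the methyl carbon (C10) | O=C1C=C[C@@H](O[Si](C)(C)C(C)(C)C)CC1C | intermediate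
3 | (4S,6R)-4-[(tert-butyldimethylsilyl)oxy]-6-methyl-6-[2-(phenylsulfinyl)ethyl]cyclohex-2-en-1-one, sulfinylethyl arm trans to OTBS, both sulfur epimers | O=C1C=C[C@@H](O[Si](C)(C)C(C)(C)C)C[C@]1(C)CCS(=O)c2ccccc2 | intermediate
4 | (4S,6R)-4-[(tert-butyldimethylsilyl)oxy]-6-ethenyl-6-methylcyclohex-2-en-1-one, vinyl trans to OTBS | O=C1C=C[C@@H](O[Si](C)(C)C(C)(C)C)C[C@]1(C)C=C | intermediate
5 | chloromagnesium enolate (O–MgCl on C5, C5=C6) of the isopropyl adduct; C7 isopropyl trans to C8 OTBS and cis to the C10 vinyl | Cl[Mg]OC1=C[C@H](C(C)C)[C@@H](O[Si](C)(C)C(C)(C)C)C[C@]1(C)C=C | intermediate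
6 | (3S,4S,6R)-4-[(tert-butyldimethylsilyl)oxy]-6-ethenyl-6-methyl-3-(propan-2-yl)cyclohex-1-en-1-yl trifluoromethanesulfonate | FC(F)(F)S(=O)(=O)OC1=C[C@H](C(C)C)[C@@H](O[Si](C)(C)C(C)(C)C)C[C@]1(C)C=C | intermediate
7 | tert-butyl{[(1S,2S,5R)-5-ethenyl-5-methyl-2-(propan-2-yl)cyclohex-3-en-1-yl]oxy}dimethylsilane (C5=C6 alkene) | C1=C[C@H](C(C)C)[C@@H](O[Si](C)(C)C(C)(C)C)C[C@]1(C)C=C | intermediate
8 | C5–C6 epoxide of 7, oxirane oxygen trans to the C7 isopropyl and to the C10 vinyl group | O1[C@H]2[C@@H]1[C@H](C(C)C)[C@@H](O[Si](C)(C)C(C)(C)C)C[C@]2(C)C=C | intermediate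
9 | cyclohexanol: C5–OH trans to C6–O-(4-methoxybenzyl); C6 ether cis to C7 isopropyl; C8 OTBS trans to isopropyl; C10 methyl and vinyl, vinyl cis to isopropyl | O[C@H]1[C@H](OCc2ccc(OC)cc2)[C@H](C(C)C)[C@@H](O[Si](C)(C)C(C)(C)C)C[C@]1(C)C=C | intermediate
10 | C5 ketone of 9 (6-PMB-oxy, 5-isopropyl, 4-OTBS, 2-methyl-2-vinyl cyclohexanone) | O=C1[C@H](OCc2ccc(OC)cc2)[C@H](C(C)C)[C@@H](O[Si](C)(C)C(C)(C)C)C[C@]1(C)C=C | intermediate
11 | tertiary carbinol: C5 OH cis to C6–OPMB and to the C10 vinyl; C5 isopropenyl trans to the C10 vinyl; other centres as in 10 | C=C(C)[C@@]1(O)[C@H](OCc2ccc(OC)cc2)[C@H](C(C)C)[C@@H](O[Si](C)(C)C(C)(C)C)C[C@]1(C)C=C | intermediate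
12 | potassium alkoxide of 11 | C=C(C)[C@@]1([O-])[C@H](OCc2ccc(OC)cc2)[C@H](C(C)C)[C@@H](O[Si](C)(C)C(C)(C)C)C[C@]1(C)C=C.[K+] | intermediate
13 | potassium enolate of the ten-membered ketone: C1=C10 E, C4=C5(O–K) with C3 and C6 trans, C6 OPMB, C7 isopropyl, C8 OTBS | CC(C)(C)[Si](C)(C)O[C@H]1C/C(C)=C/CC/C(C)=C([O-])/[C@H](OCc2ccc(OC)cc2)[C@@H]1C(C)C.[K+] | intermediate
14 | ten-membered enol triflate: as 13 with C5–OSO2CF3 | CC(C)(C)[Si](C)(C)O[C@H]1C/C(C)=C/CC/C(C)=C(OS(=O)(=O)C(F)(F)F)/[C@H](OCc2ccc(OC)cc2)[C@@H]1C(C)C | intermediate
15 | (1(10)E,4E,6S,7S,8S)-8-[(tert-butyldimethylsilyl)oxy]-6-[(4-methoxybenzyl)oxy]germacra-1(10),4-diene | CC(C)(C)[Si](C)(C)O[C@H]1C/C(C)=C/CC/C(C)=C/[C@H](OCc2ccc(OC)cc2)[C@@H]1C(C)C | intermediate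
16 | (1(10)E,4E,6S,7R,8S)-6-[(4-methoxybenzyl)oxy]germacra-1(10),4-dien-8-ol | O[C@H]1C/C(C)=C/CC/C(C)=C/[C@H](OCc2ccc(OC)cc2)[C@@H]1C(C)C | intermediate
17 | (E)-3-(4-acetoxy-3-methoxyphenyl)prop-2-enoic acid (4-O-acetylferulic acid) | COc1cc(/C=C/C(=O)O)ccc1OC(C)=O | starting material
18 | 8-O-(4-O-acetylferuloyl) ester of 16 | COc1cc(/C=C/C(=O)O[C@H]2C/C(C)=C/CC/C(C)=C/[C@H](OCc3ccc(OC)cc3)[C@@H]2C(C)C)ccc1OC(C)=O | intermediate
19 | (1(10)E,4E,6S,7S,8S)-6-hydroxygermacra-1(10),4-dien-8-yl (E)-4-O-acetylferulate | COc1cc(/C=C/C(=O)O[C@H]2C/C(C)=C/CC/C(C)=C/[C@H](O)[C@@H]2C(C)C)ccc1OC(C)=O | intermediate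
20 | (1(10)E,4E,6S,7S,8S)-6-hydroxygermacra-1(10),4-dien-8-yl (E)-ferulate | COc1cc(/C=C/C(=O)O[C@H]2C/C(C)=C/CC/C(C)=C/[C@H](O)[C@@H]2C(C)C)ccc1O | target

## Step count and risks

Total steps: 15. Longest linear sequence: 15 steps (1 to 20); acid 17 is purchased.

Steps most likely to fail:

- **Step 10 (key step).** The rearrangement must pass through the ring-inverted conformer, so it may be slow, and the enolate may then be lost by proton exchange or C-sulfonylation before O-sulfonylation in the crown-ether medium, which would erase the defined regiochemistry and geometry. Fallback, setting out from 11: the alkoxide is generated as before, but the rearranged enolate is quenched at −78 °C with Me3SiCl to give the ten-membered trimethylsilyl enol ether F1, which is isolated. MeLi in THF at 0 °C then regenerates the enolate as its lithium salt, free of crown ether and hydride, and PhNTf2 converts it into 14, where the route is rejoined.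

- **Step 7.** Lewis-acid activation may ionise the epoxide towards the neopentyl carbon C5 with 1,2-shift of a C10 substituent, or the alcohol may attack the wrong carbon or self-condense. Fallback, setting out from 4: copper-catalysed addition of i-PrMgCl with aqueous quench gives the saturated ketone F2. Bromination with PhNMe3Br3 in THF should give the equatorial α-bromo ketone F3 (bromine trans to isopropyl). Substitution by 4-methoxybenzyl alcohol assisted by AgOTf and 2,6-di-tert-butylpyridine, with inversion, delivers 10, where the route is rejoined.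

- **Step 2.** Conjugate addition of the hindered tetrasubstituted enolate may be slow or reversible, and facial discrimination by the remote silyloxy group may be poor; the wrong C10 epimer would end in a cis-dialkenyl carbinol. Fallback, setting out from 2: copper-catalysed addition of i-PrMgCl gives the saturated ketone F4. Me3SiCl, NaI and Et3N in MeCN give the more substituted trimethylsilyl enol ether F5. A Mukaiyama aldol reaction with acetaldehyde (BF3·OEt2, −78 °C) on the chair anchored by the equatorial isopropyl and silyloxy groups should give the axial β-hydroxy ketone F6. Burgess dehydration gives the vinyl ketone F2, and KN(SiMe3)2 with PhNTf2 converts it into 6, where the route is rejoined.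

## Further compounds

F1 | step 10 | trimethylsilyl enol ether of the ten-membered ketone (C5–OSiMe3, C3 and C6 trans, other groups as in 14) | CC(C)(C)[Si](C)(C)O[C@H]1C/C(C)=C/CC/C(C)=C(O[Si](C)(C)C)/[C@H](OCc2ccc(OC)cc2)[C@@H]1C(C)C
F2 | step 7 | (2R,4S,5R)-4-[(tert-butyldimethylsilyl)oxy]-2-ethenyl-2-methyl-5-(propan-2-yl)cyclohexan-1-one | O=C1C[C@H](C(C)C)[C@@H](O[Si](C)(C)C(C)(C)C)C[C@]1(C)C=C
F3 | step 7 | 6-bromo derivative of F2, bromine on C6 trans to the C7 isopropyl group | O=C1[C@@H](Br)[C@H](C(C)C)[C@@H](O[Si](C)(C)C(C)(C)C)C[C@]1(C)C=C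
F4 | step 2 | (4S,5R)-4-[(tert-butyldimethylsilyl)oxy]-2-methyl-5-(propan-2-yl)cyclohexan-1-one, both C2 epimers | O=C1C[C@H](C(C)C)[C@@H](O[Si](C)(C)C(C)(C)C)CC1C
F5 | step 2 | trimethylsilyl enol ether of F4 with the C5=C10 double bond | C[Si](C)(C)OC=1C[C@H](C(C)C)[C@@H](O[Si](C)(C)C(C)(C)C)CC=1C
F6 | step 2 | 2-(1-hydroxyethyl)-2-methyl ketone, hydroxyethyl arm cis to isopropyl, both carbinol epimers | O=C1C[C@H](C(C)C)[C@@H](O[Si](C)(C)C(C)(C)C)C[C@]1(C)C(C)O
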